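## The problem

Numbering used throughout: C1 is the isobutyryl bridgehead, C2 the gem-dimethyl carbon, C3 the prenyl-bearing CH, C4 the CH2, C5 the prenyl bridgehead, C6 the carbinol carbon, C7 the ketone next to it and C8 the one-carbon ketone bridge.

- Target 25 is a bicyclo[3.2.1]octane. A cyclopentane ring (C1, C7, C6, C5, C8) carries three adjacent oxygenated carbons and is spanned from C1 to C5 by the bridge C2-C3-C4. C1 and C2 are neighbouring quaternary carbons.
- There are four stereocentres (C1, C3, C5, C6). C1 and C5 are tied together by the bicycle. The C3 prenyl group is exo (equatorial on the chair ring C1-C2-C3-C4-C5-C8, turned away from the C6-C7 bridge). The C6 acyl group is also exo (on the side of C8), with the hydroxyl endo. Both can therefore be set on the finished bicycle from its open face, so only C1 needs absolute control.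
- C1 is awkward. It carries three acyl carbons and a tert-alkyl group, and its handedness rests only on which flanking ring carbonyl is C7 and which is C8.
- Several groups will not survive rough treatment:
  - the triacyl carbon C1 is cleaved by nucleophiles and alkoxides (retro-Claisen);
  - the C6 ketol, flanked by C7=O and the side-chain carbonyl, is open to retro-aldol, acyloin shift and 1,3-diketone cleavage;
  - the Z-configured gamma-hydroxy enone can isomerise or close to a lactol;
  - the two prenyl alkenes are exposed to acid, electrophilic halogen and singlet oxygen.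
- The feature that makes the key step possible: C5 lies between the C6 and C8 carbonyls, so it is a natural 1,3-dicarbonyl radical site. C3 and C4 are the two vinyl carbons of a 2-methylbut-3-en-2-yl group on C1. A cyclopentane-1,2,4-trione with that group next to the radical site therefore holds the whole six-membered ring in open form.

## Retrosynthesis

**25 to 23 (through 24).** The C-CH3 bond of the side-chain carbinol is cut and the C6 hydroxyl is carried as a trimethylsilyl ether. This leaves a methyl ketone, the only carbonyl of 23 that is not next to a quaternary carbon. Building the tertiary carbinol earlier would require a Z-vinyl anion and a separate acylation at the crowded C6. The forward reaction must add one methyl group 1,2 to that ketone without conjugate addition and without base-induced cleavage at C6.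

**23 to 21 (through 22), and 21 to 17 + 18 (through 19, 20).** The Z-enedione of 23 is an oxidised 2,5-disubstituted furan, and the furan is cut from C6. The ring holds the future alkene in the Z geometry. 2-Lithio-5-methylfuran 19 is an acyl anion equivalent that brings five of the six side-chain carbons and sets both C6 substituents in one addition. An acetylide route would need a later ketone installation and a semi-reduction. The precursor 17 has no C6 stereocentre. The addition must choose C6 over C7 and the exo face, and the alkoxide 20 must be silylated before it can fragment.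

**17 to 16.** The C3 prenyl group is cut at its double bond. A radical allyl transfer can deliver allyl but not prenyl, because a prenylstannane would hand over its tertiary end. Cross-metathesis of the terminal alkene of 16 is all that is asked.

**16 to 13 + 14 (through 15).** Bonds C5-C4 and C3-CH2 are cut. This removes the six-membered ring and two stereocentres at once and leaves a monocyclic trione whose single fixed stereocentre, C1, then dictates C5. Cutting C1-C7 or C1-C2 instead would leave C1 to be made as a quaternary carbon during ring closure. The forward reaction must close 6-endo, must cyclise before the allyl donor intervenes, and must accept the allyl group on the exo face of C3.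

**13 to 11 (through 12), 11 to 10, and 10 to 7 + 8 (through 9).** The C-Br bond and the O-Si bond are cut, then the bond between the quaternary carbons C1 and C2, which a Claisen rearrangement of the O-prenyl enol ether 9 forms.
- No other general reaction joins a tertiary allyl terminus to a fully substituted triacyl carbon.
- The rearrangement is planned as a racemic reaction followed by resolution (10 to 11). The two ring carbonyls flanking the acyl carbon are nearly alike, so 9 forms as an E/Z mixture. A catalyst that selects one face of the allyl vinyl ether would turn the two geometries into opposite enantiomers.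
- Resolution is placed here because the stereocentre first exists in 10, only four steps from commodity chemicals.

**7 to 6, 6 to 3 + 4 (through 5), and 3 to 1 + 2.** The silyl ether is removed, then the two ring bonds to the oxalate carbons (C1-C7 and C5-C6 in the numbering of the target), then the acyl bond of the 1,3-diketone.
- Putting the isobutyryl group in before the ring is closed avoids a C-acylation of a trione, and it avoids the hot acid that removal of a second oxalyl group would need.
- The C5 prenyl group arrives with ketone 1.
- The silyl ether in 7 blocks the second enol, so that O-prenylation can only occur at the acyl enol.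

## Roads not taken

**Alternative 1:** The cut is C1-C7. In the forward step (CF3CO)2O turns the acetic acid arm of the cyclohexenyl enol ether A2 into a mixed anhydride. The enol ether carbon C1 attacks it and the O-methyl group is lost, giving dione A1.
- Merits: it is a closed-shell, tin-free closure. C6 is left as the only enolisable methylene, so later work at C6 has no regiochemical question. The chosen plan cannot claim this, since it must tell the C6 ketone from the C7 ketone.
- Weak points: the nucleophilic carbon already bears the isobutyryl group and sits beside the gem-dimethyl carbon, so a deactivated, crowded enol ether must form the triacyl quaternary centre. The medium is strongly acidic in the presence of two prenyl groups. A2 needs C3 and C5 set on a cyclohexene in separate operations. After closure, C6 still needs its hydroxyl and its acyl chain by two enolate reactions at a neopentyl position.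
- Comparison: the chosen plan sets against the C6 advantage a shorter endgame (both C6 substituents in one addition) and a key step that creates C3 and C5 together.

**Alternative 2:** The cuts are C5-C4 and C1-C2. In the forward step the bis(silyloxy)cyclopentadienone A4 combines through its two diene termini with the cation released from A5 by AgBF4 in a (4+3) cycloaddition to give A3.
- Merits: it is the most convergent road. Both bridgeheads, the vicinal quaternary pair and the C8 ketone arise in one step, and C6 and C7 arrive masked as an enediol.
- Weak points: A4 is an antiaromatic dienone that should dimerise, and it is electron-poor at the acyl-bearing terminus. The more hindered regiochemistry (the dimethyl end bonding to C1) is the one needed. The product is racemic with no handle for induction. C3 arrives as a ketone that must become a prenyl-bearing CH of defined configuration among four other carbonyls. The enediol bis-silyl ether does not distinguish C6 from C7.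
- Comparison: it is shorter on paper to the core, but every selectivity is open. The chosen plan delivers C3 with the right carbon substituent and configuration in the ring-forming step.

**Alternative 3:** The cut is C5-C4 as in the chosen plan, but made by polar means. With catalytic Cs2CO3 the enolate carbon C5 of trione A7 adds to the tethered acrylate, and protonation at C3 gives ester A6.
- Merits: as a ring closure this is probably more reliable than the radical step. It uses a soft enolate and catalytic base, needs no bromination and no tin, and the exo ester can be reached by equilibration. A7 is reachable by the same O-alkylation and rearrangement logic.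
- Weak points: C3 arrives as a tert-butyl ester. Turning it into CH2-CH=CMe2 needs reduction and a chain extension by two carbons, with hydride and ylide or organometal reagents in the presence of four ketones, one of them part of a triacyl carbon. The Michael addition is also reversible.
- Comparison: the chosen plan sets against the safer closure the fact that its C3 substituent is one cross-metathesis away from prenyl.

Key step: step 7

## Route

Remark on numbering: bicyclic compounds keep the locants defined in "The problem", also where lowest-locant rules would exchange C6 and C7. "Prenyl" is 3-methylbut-2-enyl and "isobutyryl" is 2-methylpropanoyl.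

Remark on the target: 25 is taken as the open Z hydroxy enone; its five-membered lactol is regarded as the same compound in equilibrium.

Step 1
Reactants: 1 6-methylhept-5-en-2-one; 2 isobutyryl chloride
Product: 3 2,9-dimethyldec-8-ene-3,5-dione
Conditions: 1 (2.0 equiv), LiN(iPr)2 (2.0 equiv), THF, -78 °C; then 2 (1.0 equiv), -78 to 0 °C; aq. NH4Cl
Reagents that add atoms: none
Why: C-acylation of the kinetic, methyl-side lithium enolate by an acid chloride is a standard 1,3-diketone synthesis; the second equivalent of enolate deprotonates the product, which suppresses O- and bis-acylation, and that equivalent of 1 is recovered.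

Step 2
Reactants: 3 2,9-dimethyldec-8-ene-3,5-dione; 4 diethyl oxalate
Product: 6 3-isobutyryl-5-prenylcyclopentane-1,2,4-trione (dienol form), via trioxo ester 5 (not isolated)
Conditions: NaH (4 equiv), 4 (1.1 equiv), 1,2-dimethoxyethane, 0 to 60 °C; then 1 M HCl
Reagents that add atoms: none
Why: Claisen condensation at the terminal methylene of the diketone dianion, the only position that can be acylated productively, is followed by Dieckmann closure of the central carbanion onto the keto ester; this is the double oxalate condensation that turns dialkyl ketones into cyclopentane-1,2,4-triones, and the doubly enolised product is the thermodynamic sink.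

Step 3
Reactants: 6 3-isobutyryl-5-prenylcyclopentane-1,2,4-trione
Product: 7 2-isobutyryl-4-prenyl-5-(triisopropylsilyloxy)cyclopent-4-ene-1,3-dione (silyl ether of the ring enol oxygen next to the prenyl carbon; acyl group as its chelated enol)
Conditions: iPr3SiCl (1.05 equiv), imidazole (2.2 equiv), CH2Cl2, 0 °C to rt
Reagents that add atoms: chlorotriisopropylsilane, CC(C)[Si](Cl)(C(C)C)C(C)C
Why: Silyl groups exchange among enol oxygens, so the mono-silyl ether should settle under thermodynamic control on the ring diosphenol oxygen, which leaves the acyl group in its strongly hydrogen-bonded enol; a silyl ether on either ring oxygen flanking the acyl carbon would have to be a cyclopentadienone.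

Step 4
Reactants: 7 2-isobutyryl-4-prenyl-5-(triisopropylsilyloxy)cyclopent-4-ene-1,3-dione; 8 3-methylbut-2-en-1-ol
Product: 10 rac-2-isobutyryl-2-(2-methylbut-3-en-2-yl)-4-prenyl-5-(triisopropylsilyloxy)cyclopent-4-ene-1,3-dione, via O-prenyl enol ether 9 (not isolated)
Conditions: 8 (1.3 equiv), PPh3, iPrO2CN=NCO2iPr, toluene, 0 °C to rt; then 100 °C
Reagents that add atoms: none
Why: Mitsunobu O-alkylation of the acidic chelated enol (the ring oxygens cannot be alkylated without forming a cyclopentadienone) is followed by thermal Claisen rearrangement, which joins the tertiary allyl terminus to the acyl-bearing carbon from either enol ether geometry; the quaternary centre is formed as the racemate.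

Step 5
Reactants: 10 rac-2-isobutyryl-2-(2-methylbut-3-en-2-yl)-4-prenyl-5-(triisopropylsilyloxy)cyclopent-4-ene-1,3-dione
Product: 11 (2R)-2-isobutyryl-2-(2-methylbut-3-en-2-yl)-4-prenyl-5-(triisopropylsilyloxy)cyclopent-4-ene-1,3-dione
Conditions: preparative HPLC, immobilised cellulose tris(3,5-dichlorophenylcarbamate) phase, hexane/EtOAc
Reagents that add atoms: none
Why: Resolution of a neutral, non-epimerisable quaternary stereocentre on a chiral stationary phase at the first point where it exists; the (R) antipode would be identified by anomalous-dispersion X-ray analysis of bromide 13 or of a crystalline derivative.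

Step 6
Reactants: 11 (2R)-2-isobutyryl-2-(2-methylbut-3-en-2-yl)-4-prenyl-5-(triisopropylsilyloxy)cyclopent-4-ene-1,3-dione
Product: 13 (3R,5S)-3-bromo-5-isobutyryl-5-(2-methylbut-3-en-2-yl)-3-prenylcyclopentane-1,2,4-trione (one C3 epimer drawn; its epimer serves equally), via enol 12 (not isolated)
Conditions: Bu4NF, AcOH, THF, 0 °C; then NBS (1.05 equiv), 0 °C, dark
Reagents that add atoms: N-bromosuccinimide, O=C1CCC(=O)N1Br
Why: Fluoride cleaves the vinylogous silyl ester, and the freed enol of the cyclic 1,3-diketone is brominated at carbon by NBS much faster than the isolated alkenes (alpha-halogenation of a 2-substituted 1,3-dicarbonyl compound); the C3 configuration is irrelevant because that carbon becomes a planar radical.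

Step 7
Reactants: 13 (3R,5S)-3-bromo-5-isobutyryl-5-(2-methylbut-3-en-2-yl)-3-prenylcyclopentane-1,2,4-trione; 14 allyltributylstannane
Product: 16 (1R,3R,5R)-3-allyl-1-isobutyryl-2,2-dimethyl-5-prenylbicyclo[3.2.1]octane-6,7,8-trione, via bicyclic bromide 15 (not isolated)
Conditions: 14 (0.1 equiv), AIBN (0.1 equiv), PhH (0.02 M), 80 °C; then concentrate to 0.2 M, 14 (8 equiv), AIBN (0.2 equiv), 80 °C
Reagents that add atoms: none
Why: Tin radicals from 14 and AIBN abstract bromine from 13; the C5 radical, planar and delocalised into the C6 and C8 carbonyls, adds to the unsubstituted vinyl terminus (bond C5-C4, ring C1-C2-C3-C4-C5-C8, 6-endo-trig), and with little stannane present the secondary C3 radical takes bromine from a further molecule of 13, carrying an atom-transfer chain to bromide 15. In the second phase tin radicals re-form the C3 radical from 15, and 14 at high concentration captures it with loss of Bu3Sn (bond C3-CH2). The closest known reactions are stannane-chain and atom-transfer cyclisations of 2-halo-1,3-dicarbonyl radicals onto alkenes and the Keck allylation of alkyl bromides. The 6-endo mode is secured by an electrophilic radical meeting the unhindered CH2 terminus, by the neopentyl internal alkene carbon, by the C8 carbonyl lying inside the forming ring and by the strain of the bicyclo[2.2.1] alternative. C5 is controlled by C1, since the tether reaches only the face of the cyclopentane that carries the 2-methylbut-3-en-2-yl group, so the prenyl group becomes the bridgehead substituent. C3 is controlled by the bicycle, since the stannane meets the C3 radical on the face turned away from the C6-C7 bridge, which places allyl exo. The step needs cyclisation to precede allyl transfer, which the stannane-poor first phase provides, and allyl capture to outrun ring reopening, which the high stannane concentration of the second phase serves.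

Step 8
Reactants: 16 (1R,3R,5R)-3-allyl-1-isobutyryl-2,2-dimethyl-5-prenylbicyclo[3.2.1]octane-6,7,8-trione
Product: 17 (1R,3R,5R)-1-isobutyryl-2,2-dimethyl-3,5-diprenylbicyclo[3.2.1]octane-6,7,8-trione
Conditions: second-generation Grubbs catalyst (5 mol %), 2-methylbut-2-ene/CH2Cl2, 40 °C
Reagents that add atoms: 2-methylbut-2-ene, CC=C(C)C
Why: Cross-metathesis of a terminal alkene with a trisubstituted partner in large excess; the existing prenyl group can only exchange degenerately and the ketones are inert to the ruthenium carbene.

Step 9
Reactants: 17 (1R,3R,5R)-1-isobutyryl-2,2-dimethyl-3,5-diprenylbicyclo[3.2.1]octane-6,7,8-trione; 18 2-methylfuran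
Product: 21 (1R,3R,5S,6S)-1-isobutyryl-2,2-dimethyl-6-(5-methylfuran-2-yl)-3,5-diprenyl-6-(trimethylsilyloxy)bicyclo[3.2.1]octane-7,8-dione, via 5-methyl-2-furyllithium 19 (not isolated), via lithium alkoxide 20 (not isolated)
Conditions: 18, n-BuLi, THF, 0 °C; added to 17, THF, -78 °C; then Me3SiOTf, -78 °C; aq. NaHCO3
Reagents that add atoms: trimethylsilyl trifluoromethanesulfonate, C[Si](C)(C)OS(=O)(=O)C(F)(F)F
Why: 1,2-Addition of a heteroaryllithium to the more accessible carbonyl of a non-enolisable vicinal diketone: C7 is shielded by the isobutyryl group and the gem-dimethyl carbon around C1 and C8 by both bridgeheads, and attack on the exo face (the side of C8, away from the C2-C4 bridge) sets C6 with the oxygen endo. Silylation at -78 °C removes the alkoxide before retro-aldol opening can occur.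

Step 10
Reactants: 21 (1R,3R,5S,6S)-1-isobutyryl-2,2-dimethyl-6-(5-methylfuran-2-yl)-3,5-diprenyl-6-(trimethylsilyloxy)bicyclo[3.2.1]octane-7,8-dione
Product: 23 (1R,3R,5S,6S)-1-isobutyryl-2,2-dimethyl-6-[(2Z)-4-oxopent-2-enoyl]-3,5-diprenyl-6-(trimethylsilyloxy)bicyclo[3.2.1]octane-7,8-dione, via furan endoperoxide 22 (not isolated)
Conditions: O2, visible light, tetraphenylporphyrin (cat.), CH2Cl2, -78 °C; then Me2S, -78 to 0 °C
Reagents that add atoms: oxygen, O=O
Why: Singlet oxygen adds across the 2,5-positions of a dialkylfuran ([4+2]) much faster than it undergoes the ene reaction with trisubstituted alkenes, and reduction of the endoperoxide by Me2S unveils the cis-enedione, whose Z geometry is inherited from the ring; the silyl ether keeps the chain from closing to a pyranone hemiketal.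

Step 11
Reactants: 23 (1R,3R,5S,6S)-1-isobutyryl-2,2-dimethyl-6-[(2Z)-4-oxopent-2-enoyl]-3,5-diprenyl-6-(trimethylsilyloxy)bicyclo[3.2.1]octane-7,8-dione
Product: 25 (1R,3R,5S,6S)-6-hydroxy-6-[(2Z)-4-hydroxy-4-methylpent-2-enoyl]-1-isobutyryl-2,2-dimethyl-3,5-diprenylbicyclo[3.2.1]octane-7,8-dione, via silyl ether of the target 24 (not isolated)
Conditions: MeMgBr, CeCl3, THF, -78 °C; then 1 M HCl, THF, 0 °C
Reagents that add atoms: methylmagnesium bromide, C[Mg]Br
Why: The organocerium reagent formed from MeMgBr and CeCl3 adds 1,2 to the methyl ketone, the only carbonyl of 23 not flanked by a quaternary carbon, and avoids conjugate addition to the enedione; dilute acid then hydrolyses the trimethylsilyl ether without touching a stereocentre.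

## Compound list

1 | 6-methylhept-5-en-2-one | CC(=O)CCC=C(C)C | starting material
2 | isobutyryl chloride | CC(C)C(Cl)=O | starting material
3 | 2,9-dimethyldec-8-ene-3,5-dione | CC(C)C(=O)CC(=O)CCC=C(C)C | intermediate
4 | diethyl oxalate | CCOC(=O)C(=O)OCC | starting material
5 | ethyl 7-methyl-3-(3-methylbut-2-enyl)-2,4,6-trioxooctanoate (sodium enolate in the flask, drawn neutral) | CCOC(=O)C(=O)C(CC=C(C)C)C(=O)CC(=O)C(C)C | intermediate (not isolated)
6 | 3-isobutyryl-5-prenylcyclopentane-1,2,4-trione (dienol form drawn) | CC(C)C(O)=C1C(=O)C(O)=C(CC=C(C)C)C1=O | intermediate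
7 | 2-isobutyryl-4-prenyl-5-(triisopropylsilyloxy)cyclopent-4-ene-1,3-dione (acyl group as enol) | CC(C)C(O)=C1C(=O)C(O[Si](C(C)C)(C(C)C)C(C)C)=C(CC=C(C)C)C1=O | intermediate
8 | 3-methylbut-2-en-1-ol (prenol) | CC(C)=CCO | starting material
9 | 2-[2-methyl-1-(3-methylbut-2-enyloxy)propylidene]-4-prenyl-5-(triisopropylsilyloxy)cyclopent-4-ene-1,3-dione (E/Z mixture) | CC(C)C(OCC=C(C)C)=C1C(=O)C(O[Si](C(C)C)(C(C)C)C(C)C)=C(CC=C(C)C)C1=O | intermediate (not isolated)
10 | rac-2-isobutyryl-2-(2-methylbut-3-en-2-yl)-4-prenyl-5-(triisopropylsilyloxy)cyclopent-4-ene-1,3-dione | C=CC(C)(C)C1(C(=O)C(C)C)C(=O)C(O[Si](C(C)C)(C(C)C)C(C)C)=C(CC=C(C)C)C1=O | intermediate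
11 | (2R)-2-isobutyryl-2-(2-methylbut-3-en-2-yl)-4-prenyl-5-(triisopropylsilyloxy)cyclopent-4-ene-1,3-dione | C=CC(C)(C)[C@]1(C(=O)C(C)C)C(=O)C(O[Si](C(C)C)(C(C)C)C(C)C)=C(CC=C(C)C)C1=O | intermediate
12 | (5R)-5-isobutyryl-5-(2-methylbut-3-en-2-yl)-3-prenylcyclopentane-1,2,4-trione (2-enol drawn) | C=CC(C)(C)[C@]1(C(=O)C(C)C)C(=O)C(O)=C(CC=C(C)C)C1=O | intermediate (not isolated)
13 | (3R,5S)-3-bromo-5-isobutyryl-5-(2-methylbut-3-en-2-yl)-3-prenylcyclopentane-1,2,4-trione (one C3 epimer drawn) | C=CC(C)(C)[C@]1(C(=O)C(C)C)C(=O)C(=O)[C@@](Br)(CC=C(C)C)C1=O | intermediate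
14 | allyltributylstannane | C=CC[Sn](CCCC)(CCCC)CCCC | starting material
15 | (1R,5R)-3-bromo-1-isobutyryl-2,2-dimethyl-5-prenylbicyclo[3.2.1]octane-6,7,8-trione (both C3 epimers) | BrC1C[C@]2(CC=C(C)C)C(=O)[C@@](C(=O)C(C)C)(C(=O)C2=O)C1(C)C | intermediate (not isolated)
16 | (1R,3R,5R)-3-allyl-1-isobutyryl-2,2-dimethyl-5-prenylbicyclo[3.2.1]octane-6,7,8-trione | C=CC[C@@H]1C[C@]2(CC=C(C)C)C(=O)[C@@](C(=O)C(C)C)(C(=O)C2=O)C1(C)C | intermediate
17 | (1R,3R,5R)-1-isobutyryl-2,2-dimethyl-3,5-diprenylbicyclo[3.2.1]octane-6,7,8-trione | CC(C)=CC[C@@H]1C[C@]2(CC=C(C)C)C(=O)[C@@](C(=O)C(C)C)(C(=O)C2=O)C1(C)C | intermediate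
18 | 2-methylfuran | Cc1ccco1 | starting material
19 | 5-methyl-2-furyllithium | [Li]c1ccc(C)o1 | intermediate (not isolated)
20 | lithium (1R,3R,5S,6S)-1-isobutyryl-2,2-dimethyl-6-(5-methylfuran-2-yl)-7,8-dioxo-3,5-diprenylbicyclo[3.2.1]octan-6-olate | CC(C)=CC[C@@H]1C[C@]2(CC=C(C)C)C(=O)[C@@](C(=O)C(C)C)(C(=O)[C@@]2([O-])c3ccc(C)o3)C1(C)C.[Li+] | intermediate (not isolated)
21 | (1R,3R,5S,6S)-1-isobutyryl-2,2-dimethyl-6-(5-methylfuran-2-yl)-3,5-diprenyl-6-(trimethylsilyloxy)bicyclo[3.2.1]octane-7,8-dione | CC(C)=CC[C@@H]1C[C@]2(CC=C(C)C)C(=O)[C@@](C(=O)C(C)C)(C(=O)[C@@]2(O[Si](C)(C)C)c3ccc(C)o3)C1(C)C | intermediate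
22 | 2,5-endoperoxide of the furan ring of 21 (4-methyl-2,3,7-trioxabicyclo[2.2.1]hept-5-en-1-yl group on C6; core as in 21; both endoperoxide diastereomers) | CC(C)=CC[C@@H]1C[C@]2(CC=C(C)C)C(=O)[C@@](C(=O)C(C)C)(C(=O)[C@@]2(O[Si](C)(C)C)C3(OOC4(C)C=C3)O4)C1(C)C | intermediate (not isolated)
23 | (1R,3R,5S,6S)-1-isobutyryl-2,2-dimethyl-6-[(2Z)-4-oxopent-2-enoyl]-3,5-diprenyl-6-(trimethylsilyloxy)bicyclo[3.2.1]octane-7,8-dione | CC(C)=CC[C@@H]1C[C@]2(CC=C(C)C)C(=O)[C@@](C(=O)C(C)C)(C(=O)[C@@]2(O[Si](C)(C)C)C(=O)/C=C\C(C)=O)C1(C)C | intermediate
24 | (1R,3R,5S,6S)-6-[(2Z)-4-hydroxy-4-methylpent-2-enoyl]-1-isobutyryl-2,2-dimethyl-3,5-diprenyl-6-(trimethylsilyloxy)bicyclo[3.2.1]octane-7,8-dione | CC(C)=CC[C@@H]1C[C@]2(CC=C(C)C)C(=O)[C@@](C(=O)C(C)C)(C(=O)[C@@]2(O[Si](C)(C)C)C(=O)/C=C\C(C)(C)O)C1(C)C | intermediate (not isolated)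
25 | (1R,3R,5S,6S)-6-hydroxy-6-[(2Z)-4-hydroxy-4-methylpent-2-enoyl]-1-isobutyryl-2,2-dimethyl-3,5-diprenylbicyclo[3.2.1]octane-7,8-dione | CC(C)=CC[C@@H]1C[C@]2(CC=C(C)C)C(=O)[C@@](C(=O)C(C)C)(C(=O)[C@@]2(O)C(=O)/C=C\C(C)(C)O)C1(C)C | target

## Step count and least certain steps

Total: 11 steps. Longest linear sequence: 11 steps (1 to 25). Compounds 4, 8, 14 and 18 enter at steps 2, 4, 7 and 9.

**Step 7 (key step).**
- What may go wrong: the open-chain C5 radical may be captured by the stannane before it closes. In the second phase the hindered C3 radical may reopen by beta-scission to the stabilised dicarbonyl radical, which is then allylated at C5. Both paths give the monocyclic C-allyl trione. A sluggish chain at the crowded C3 radical is the third possibility.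
- Fallback: the two bond formations are separated. Setting out from 13, a bromine-atom-transfer cyclisation catalysed by CuCl and tris(2-pyridylmethyl)amine in 1,2-dichloroethane, with no allyl donor present, gives bromide 15, which is isolated. Then 15 is allylated on its own with neat 14, initiated by photolysis of (Bu3Sn)2 at room temperature, where reopening is slower. The route is rejoined at 16.

**Step 9.**
- What may go wrong: the nucleophile may attack C7, the carbonyl that is electronically more activated by the triacyl carbon C1, and retro-Claisen ring cleavage would follow. The C6 alkoxide may also collapse by retro-aldol before it is silylated.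
- Fallback: a reversible, acid-catalysed hydroxyalkylation replaces the organolithium addition. Setting out from 17, 2-methylfuran 18 and catalytic Sc(OTf)3 in CH2Cl2 at -20 °C should give, under thermodynamic control and without any alkoxide, (1R,3R,5S,6S)-6-hydroxy-1-isobutyryl-2,2-dimethyl-6-(5-methylfuran-2-yl)-3,5-diprenylbicyclo[3.2.1]octane-7,8-dione F1. F1 is then silylated (Me3SiOTf, 2,6-lutidine) to rejoin the route at 21.

**Step 11.**
- What may go wrong: the new Z-placed tertiary alkoxide may cyclise onto the neighbouring enone carbonyl, and the hemiketal alkoxide may then expel the C6 enolate (retro-Claisen with release of a butenolide). Conjugate addition is the lesser concern.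
- Fallback: the addition is run on the free C6 hydroxyl compound. Setting out from 23, HF·pyridine removes the silyl group and the chain closes to the spiro hemiketal (6-hydroxy-6-methyl-2H-pyran-3(6H)-one spiro-fused through its C2 to C6 of the bicycle) F2. With excess MeMgBr/CeCl3 the hemiketal alkoxide opens to the methyl ketone, while C6 carries an alkoxide and cannot leave as an enolate. The route is rejoined at 25.

**Step 3.**
- What may go wrong: if exchange among the oxygens is slow, silylation may occur at the acyl enol oxygen or twice, which would send the prenyl group of step 4 to the wrong oxygen.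
- Fallback: the order of events is changed so that no choice exists. Setting out from 1 and 4 (one equivalent, NaOEt, EtOH), the classical double condensation gives 3-prenylcyclopentane-1,2,4-trione F3. Its only enol is silylated (iPr3SiCl, imidazole) to 4-prenyl-5-(triisopropylsilyloxy)cyclopent-4-ene-1,3-dione F4. The remaining ring methylene is then C-acylated with 2 (MgCl2, Et3N, MeCN) to rejoin the route at 7.

Further compounds
F0 | step 7 | none | none
F1 | step 9 | (1R,3R,5S,6S)-6-hydroxy-1-isobutyryl-2,2-dimethyl-6-(5-methylfuran-2-yl)-3,5-diprenylbicyclo[3.2.1]octane-7,8-dione | CC(C)=CC[C@@H]1C[C@]2(CC=C(C)C)C(=O)[C@@](C(=O)C(C)C)(C(=O)[C@@]2(O)c3ccc(C)o3)C1(C)C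
F2 | step 11 | spiro hemiketal: 6-hydroxy-6-methyl-2H-pyran-3(6H)-one spiro-fused at its C2 to C6 of (1R,3R,5S)-1-isobutyryl-2,2-dimethyl-3,5-diprenylbicyclo[3.2.1]octane-7,8-dione (ring oxygen endo, both anomers) | CC(C)=CC[C@@H]1C[C@]2(CC=C(C)C)C(=O)[C@@](C(=O)C(C)C)(C(=O)[C@]23OC(C)(O)C=CC3=O)C1(C)C
F3 | step 3 | 3-prenylcyclopentane-1,2,4-trione (2-enol drawn) | O=C1CC(=O)C(CC=C(C)C)=C1O
F4 | step 3 | 4-prenyl-5-(triisopropylsilyloxy)cyclopent-4-ene-1,3-dione | O=C1CC(=O)C(CC=C(C)C)=C1O[Si](C(C)C)(C(C)C)C(C)C
A1 | alternative 1 | 1-isobutyryl-2,2-dimethyl-3,5-diprenylbicyclo[3.2.1]octane-7,8-dione | CC(C)=CC[C@@H]1C[C@]2(CC=C(C)C)C(=O)[C@@](C(=O)C(C)C)(C(=O)C2)C1(C)C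
A2 | alternative 1 | 2-[3-isobutyryl-2-methoxy-4,4-dimethyl-1,5-diprenylcyclohex-2-en-1-yl]acetic acid | CC(C)=CC[C@@H]1C[C@@](CC=C(C)C)(CC(=O)O)C(OC)=C(C(=O)C(C)C)C1(C)C
A3 | alternative 2 | 1-isobutyryl-2,2-dimethyl-5-prenyl-6,7-bis(tert-butyldimethylsilyloxy)bicyclo[3.2.1]oct-6-ene-3,8-dione | O=C1C[C@]2(CC=C(C)C)C(=O)[C@@](C(=O)C(C)C)(C(O[Si](C)(C)C(C)(C)C)=C2O[Si](C)(C)C(C)(C)C)C1(C)C
A4 | alternative 2 | 2-isobutyryl-5-prenyl-3,4-bis(tert-butyldimethylsilyloxy)cyclopenta-2,4-dien-1-one | CC(C)C(=O)C1=C(O[Si](C)(C)C(C)(C)C)C(O[Si](C)(C)C(C)(C)C)=C(CC=C(C)C)C1=O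
A5 | alternative 2 | (3-bromo-3-methylbut-1-en-2-yl)oxytrimethylsilane | C=C(O[Si](C)(C)C)C(C)(C)Br
A6 | alternative 3 | tert-butyl 1-isobutyryl-2,2-dimethyl-6,7,8-trioxo-5-prenylbicyclo[3.2.1]octane-3-carboxylate | CC(C)(C)OC(=O)[C@@H]1C[C@]2(CC=C(C)C)C(=O)[C@@](C(=O)C(C)C)(C(=O)C2=O)C1(C)C
A7 | alternative 3 | tert-butyl 3-[(1R)-1-isobutyryl-2,3,5-trioxo-4-prenylcyclopentyl]-3-methyl-2-methylidenebutanoate (enol drawn) | C=C(C(=O)OC(C)(C)C)C(C)(C)[C@]1(C(=O)C(C)C)C(=O)C(O)=C(CC=C(C)C)C1=O
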